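The complex with three exchanged is the odd species in the maple run: both it and the complex with two exchanged grow, yet the ratio of three to two falls from 0.595 at 0.667 min to 0.313 at 4.00 min. That fall reads as a fast equilibrium shifting as the exchanges use up incoming ligand and set free a leaving ligand that no reading shows.

the same everywhere: starting complex 0.10 M
- alder: incoming ligand 0.11 M; protic impurity 2 mM; run made earlier
- cedar: incoming ligand 0.29 M; protic impurity 2 mM; run made earlier
- maple: incoming ligand 0.73 M; protic impurity 2 mM; run made earlier
- ochre: incoming ligand 0.100 M; protic impurity 2.00 mM; time 6.0 min
- amber: incoming ligand 0.300 M; protic impurity 2.00 mM; time 6.0 min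
- grey: incoming ligand 0.900 M; protic impurity 2.00 mM; time 6.0 min

| run | time / min | complex with one exchanged / % | starting complex / % | complex with three exchanged / % | complex with two exchanged / % |
|---|---|---|---|---|---|
| alder | 0.833 | 14.3 | 81.9 | 0 | 2.1 |
| alder | 1.50 | 18.2 | 73.6 | 1.2 | 3.5 |
| alder | 2.50 | 21.6 | 64.3 | 1.5 | 11.9 |
| alder | 3.00 | 21.2 | 60.4 | 2.5 | 14.4 |
| alder | 4.00 | 23.7 | 56.3 | 3.4 | 17.9 |
| cedar | 0.333 | 14.2 | 81.2 | 0 | 0 |
| cedar | 0.667 | 21.4 | 68.1 | 1.8 | 6.7 |
| cedar | 1.33 | 23.2 | 50.2 | 6.1 | 16.6 |
| cedar | 2.00 | 23.5 | 39.0 | 6.3 | 29.8 |
| cedar | 4.00 | 17.5 | 23.1 | 6.1 | 48.5 |
| maple | 0.333 | 22.8 | 60.3 | 4.6 | 10.7 |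
| maple | 0.667 | 24.7 | 40.6 | 14.4 | 24.2 |
| maple | 1.33 | 15.1 | 17.8 | 19.3 | 45.7 |
| maple | 2.00 | 9.8 | 9.9 | 20.5 | 59.7 |
| maple | 4.00 | 3.3 | 0 | 22.1 | 70.6 |

(standard deviation of a reading: 1 percentage point)

* which of these there is most of at the end, counted by the starting complex in it, ochre (starting complex / complex with two exchanged / complex with one exchanged / complex with three exchanged)
* which of these there is most of at the end, counted by the starting complex in it, amber (starting complex / complex with two exchanged / complex with one exchanged / complex with three exchanged)
* which of these there is most of at the end, counted by the starting complex in it, grey (starting complex / complex with two exchanged / complex with one exchanged / complex with three exchanged)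
* final amount of the leader among these, as a percentage of the starting complex charged, in ochre
* final amount of the leader among these, as a percentage of the starting complex charged, in amber
* final amount of the leader among these, as a percentage of the starting complex charged, in grey



If each exchange frees one leaving ligand, c(leaving ligand) is c(starting complex charged) times the sum of one-exchanged, twice two-exchanged and three times three-exchanged, and c(incoming ligand) is its charge minus that. The last maple reading then has 0.211 M of leaving ligand and 0.519 M of incoming ligand. These give 0.127 for the exchange quotient Q, defined as c(three-exchanged)·c(leaving ligand) over c(two-exchanged)·c(incoming ligand), the reaction quotient of the last exchange.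

The second way is the last cedar reading, from a different charge, with 0.133 M of leaving ligand and 0.157 M of incoming ligand. It gives Q = 0.106, somewhat lower. Cedar's number rests on a three-exchanged reading of 6.1% against maple's 22.1%, each with a scatter of 1 percentage point, so cedar's is the looser and maple's is carried.

Q gives a split and not a pace, so my own reckoning covers grey. Two exchanges per complex as a first guess give a three-to-two ratio of 0.445. The leaving ligand that share frees, 0.231 M, corrects the ratio to 0.369. Taking the 96.0% that the last maple readings account for and treating it all as two- or three-exchanged, my reckoning puts grey at 70.1% of two-exchanged and 25.9% of three-exchanged.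

The forecast names starting complex for ochre at 51%, complex with two exchanged for amber at 68% and complex with two exchanged for grey at 69%, a little below my grey figure. It reads the three-exchanged plateau differently, as “a ligand-dependent side path, perhaps a dying catalyst linked to the impurity”.

The flasks give 53.5% of starting complex in ochre, 62.2% of complex with two exchanged in amber, 5.8 points under the forecast, and 68.0% of complex with two exchanged in grey.

    protic impurity + starting complex → quenched substrate (k = 120 /M/min)
    complex with two exchanged + incoming ligand ⇌ leaving ligand + complex with three exchanged (K = 0.130, k = 4.80 /M/min)
    starting complex + incoming ligand ⇌ leaving ligand + complex with one exchanged (K = 1.80, k = 2.10 /M/min)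
    complex with one exchanged + incoming ligand ⇌ leaving ligand + complex with two exchanged (K = 10.0, k = 4.00 /M/min)

At the asked time in amber, the relaxation half-life of the last exchange by that step alone is 0.0975 min, shorter than the 0.984 min of the exchange before it. Q applied to amber's two-exchanged and end ligands gives 7.02% of three-exchanged, and amber holds 7.21%. In the neighbour of amber charged with 0.040 M of starting complex, the same Q gives 22.0%, and that flask holds 22.4%.

The earlier runs and the new flask were computed from invented constants; the scatter is artificial.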